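## Retrosynthetic overview
- The target is a 2,3-dimethyl-1,4-diarylbutane with no rings. Its stereocenters are (2S,3R) from the guaiacyl side, which is the *meso*-type relative configuration. The two different aryl groups make it a single enantiomer.
- Disconnect the phenols to the bis-benzyl ether, then the two ArCH2–C(sp3) bonds by Negishi couplings of two CH2I termini. The two termini are differentiated as CH2I and CO2Me (→ CH2OH → CH2I).
- The C4 chain comes from one desymmetrized hemiester of *cis*-2,3-dimethylsuccinic anhydride. The cis relative configuration comes from hydrogenating dimethylmaleic anhydride, and the absolute configuration from an enantioselective alcoholysis.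
- The only ring is the transient anhydride.

**Assumptions.**
1. The cinchona-catalysed methanolysis can be tuned with the pseudo-enantiomeric catalyst to give the (2R,3S) hemiester 7. If the other antipode forms, swap the order in which the two aryl bromides are coupled.
2. Aryl bromides 2 and 4 are made by benzylation of commercial bromophenols.

## Route

**Step 1**
Reactants: 1 (4-bromo-2-methoxyphenol)
Product: 2 (1-(benzyloxy)-4-bromo-2-methoxybenzene)
Conditions: BnBr, K2CO3, DMF, rt
Reagents that add atoms: benzyl bromide, BrCc1ccccc1
Why: Williamson O-benzylation masks the phenol so it survives the organozinc and LiAlH4 steps, and it is removed by hydrogenolysis at the end.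

**Step 2**
Reactants: 3 (4-bromo-2,6-dimethoxyphenol)
Product: 4 (2-(benzyloxy)-5-bromo-1,3-dimethoxybenzene)
Conditions: BnBr, K2CO3, DMF, rt
Reagents that add atoms: benzyl bromide, BrCc1ccccc1
Why: same O-benzylation, giving the syringyl coupling partner.

**Step 3**
Reactants: 5 (2,3-dimethylmaleic anhydride)
Product: 6 (*cis*-2,3-dimethylsuccinic anhydride, (3R,4S), meso)
Conditions: H2 (1–3 atm), 10% Pd/C, EtOAc, rt
Reagents that add atoms: none
Why: heterogeneous hydrogenation delivers both H atoms to the same face of the tetrasubstituted alkene (syn addition), so both methyls end up cis. This sets the relative configuration.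

**Step 4**
Reactants: 6
Product: 7 ((2R,3S)-4-methoxy-2,3-dimethyl-4-oxobutanoic acid)
Conditions: MeOH (5 equiv), (DHQD)2AQN (10 mol%), MTBE, –20 °C
Reagents that add atoms: methanol, CO
Why: a cinchona-alkaloid-catalysed enantioselective alcoholysis desymmetrizes the meso anhydride. The catalyst chooses which of the two enantiotopic C=O groups is opened, which sets the absolute configuration of both stereocenters.

**Step 5**
Reactants: 7
Product: 8 (methyl (2S,3R)-4-hydroxy-2,3-dimethylbutanoate)
Conditions: BH3·SMe2 (1.1 equiv), THF, 0 °C → rt; neutral workup
Reagents that add atoms: none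
Why: borane reduces a carboxylic acid much faster than an ester (chemoselective acyloxyborane reduction). Neither stereocenter is touched.

**Step 6**
Reactants: 8
Product: 9 (methyl (2S,3R)-4-iodo-2,3-dimethylbutanoate)
Conditions: I2, PPh3, imidazole, CH2Cl2, 0 °C → rt
Reagents that add atoms: iodine, II
Why: an Appel iodination (SN2) occurs at the primary CH2 carbon, which is not a stereocenter, so the configuration is retained.

**Step 7**
Reactants: 9, 2
Product: 10 (methyl (2S,3S)-4-[4-(benzyloxy)-3-methoxyphenyl]-2,3-dimethylbutanoate)
Conditions: (i) Zn dust, LiCl, TMSCl/BrCH2CH2Br (cat.), THF, 50 °C; (ii) 2, Pd-PEPPSI-IPr (2 mol%), THF, rt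
Reagents that add atoms: none
Why: a Negishi coupling of a primary alkylzinc with an aryl bromide forms the ArCH2–C bond. It is remote from both stereocenters, which are unchanged. The CIP label of C3 changes from R to S only because of the priority change (CH2I → CH2Ar).

**Step 8**
Reactants: 10
Product: 11 ((2S,3S)-4-[4-(benzyloxy)-3-methoxyphenyl]-2,3-dimethylbutan-1-ol)
Conditions: LiAlH4, THF, 0 °C
Reagents that add atoms: none
Why: hydride reduction of the ester to the primary alcohol leaves the benzyl ether and aryl methyl ether intact. The α-stereocenter is not epimerized under these non-enolizing reducing conditions.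

**Step 9**
Reactants: 11
Product: 12 (1-(benzyloxy)-4-[(2S,3S)-4-iodo-2,3-dimethylbutyl]-2-methoxybenzene)
Conditions: I2, PPh3, imidazole, CH2Cl2, 0 °C → rt
Reagents that add atoms: iodine, II
Why: Appel iodination at the primary CH2OH, with no stereochemical consequence.

**Step 10**
Reactants: 12, 4
Product: 13 (2-(benzyloxy)-5-[(2R,3S)-4-[4-(benzyloxy)-3-methoxyphenyl]-2,3-dimethylbutyl]-1,3-dimethoxybenzene)
Conditions: (i) Zn, LiCl, TMSCl (cat.), THF, 50 °C; (ii) 4, Pd-PEPPSI-IPr (2 mol%), THF, rt
Reagents that add atoms: none
Why: a second Negishi coupling installs the syringyl arm. Both stereocenters are unchanged (C3 is relabelled R by priority only).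

**Step 11**
Reactants: 13
Product: 14 (target, 4-[(2R,3S)-4-(4-hydroxy-3-methoxyphenyl)-2,3-dimethylbutyl]-2,6-dimethoxyphenol)
Conditions: H2 (1 atm), 10% Pd/C, EtOAc/EtOH, rt
Reagents that add atoms: none
Why: hydrogenolysis removes both O-benzyl groups (toluene is lost) and leaves the aryl methyl ethers and the sp3 stereocenters untouched.

## Checks
- **Stereochemistry.**
  - The SMILES of 14 was rewritten from 13 with the same neighbour order at each center, and it is identical to the target SMILES.
  - The CIP analysis agrees: the guaiacyl-side carbon is S and the syringyl-side carbon is R, i.e. (2R,3S) from the syringyl side.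
  - Hemiester 7 puts R on the acid-side carbon, which becomes the guaiacyl arm, and S on the ester-side carbon, which becomes the syringyl arm.
- **Atom balance.** Each step follows from its reactants. The aryl groups enter only in steps 7 and 10 and the benzyls leave only in step 11.
- **Functional-group survival.**
  - Steps 7 and 10 (zinc-mediated couplings): the ester and the ethers survive.
  - Step 8 (LiAlH4): the benzyl ethers survive.
  - Step 11: only O-Bn is cleaved.
  - No other step places a stereocenter under epimerizing conditions.
- **Stereocenters.** Both are set in steps 3 and 4 and are never adjacent to an enolizable carbonyl after step 8.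

## Compound list
1 | 4-bromo-2-methoxyphenol | COc1cc(Br)ccc1O | starting material
2 | 1-(benzyloxy)-4-bromo-2-methoxybenzene | COc1cc(Br)ccc1OCc1ccccc1 | intermediate
3 | 4-bromo-2,6-dimethoxyphenol | COc1cc(Br)cc(OC)c1O | starting material
4 | 2-(benzyloxy)-5-bromo-1,3-dimethoxybenzene | COc1cc(Br)cc(OC)c1OCc1ccccc1 | intermediate
5 | 2,3-dimethylmaleic anhydride | CC1=C(C)C(=O)OC1=O | starting material
6 | *cis*-2,3-dimethylsuccinic anhydride (meso) | C[C@H]1[C@@H](C)C(=O)OC1=O | intermediate
7 | (2R,3S)-4-methoxy-2,3-dimethyl-4-oxobutanoic acid | OC(=O)[C@H](C)[C@H](C)C(=O)OC | intermediate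
8 | methyl (2S,3R)-4-hydroxy-2,3-dimethylbutanoate | OC[C@H](C)[C@H](C)C(=O)OC | intermediate
9 | methyl (2S,3R)-4-iodo-2,3-dimethylbutanoate | IC[C@H](C)[C@H](C)C(=O)OC | intermediate
10 | methyl (2S,3S)-4-[4-(benzyloxy)-3-methoxyphenyl]-2,3-dimethylbutanoate | COc1cc(C[C@H](C)[C@H](C)C(=O)OC)ccc1OCc1ccccc1 | intermediate
11 | (2S,3S)-4-[4-(benzyloxy)-3-methoxyphenyl]-2,3-dimethylbutan-1-ol | COc1cc(C[C@H](C)[C@H](C)CO)ccc1OCc1ccccc1 | intermediate
12 | 1-(benzyloxy)-4-[(2S,3S)-4-iodo-2,3-dimethylbutyl]-2-methoxybenzene | COc1cc(C[C@H](C)[C@H](C)CI)ccc1OCc1ccccc1 | intermediate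
13 | bis-O-benzyl ether of the target | COc1cc(C[C@H](C)[C@H](C)Cc2cc(OC)c(OCc3ccccc3)c(OC)c2)ccc1OCc1ccccc1 | intermediate
14 | 4-[(2R,3S)-4-(4-hydroxy-3-methoxyphenyl)-2,3-dimethylbutyl]-2,6-dimethoxyphenol | COc1cc(C[C@H](C)[C@H](C)Cc2cc(OC)c(O)c(OC)c2)ccc1O | target

## Step count
- Total steps: 11, including the two benzylations.
- Longest linear sequence: 9 steps (5 → 6 → 7 → 8 → 9 → 10 → 11 → 12 → 13 → 14, counting the 9 transformations).

## Three steps most likely to fail
1. **Step 4, desymmetrization.** The ee may be modest or the wrong antipode may form.
   - *Fallback:* reduce 6 with LiAlH4 to the meso diol and desymmetrize it by lipase-catalysed monoacetylation with vinyl acetate. Carry the monoacetate through the same iodination and coupling sequence, swapping the aryl order if the antipode is opposite.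
2. **Steps 7 and 10, Negishi couplings.** A β-branched alkyl-Pd species can undergo β-hydride elimination and re-insertion, which would epimerize the adjacent methyl-bearing carbon or give isomerized products.
   - *Fallback:* use a reverse-polarity, radical-type Ni-catalysed reductive coupling of the alkyl iodide with the aryl bromide (NiI2/bipyridine, Mn). There is no alkyl-Pd intermediate, and the stereocenter β to the radical is not affected.
3. **Step 5, borane reduction.** The γ-hydroxy ester 8 may lactonize to the 3,4-dimethyl-γ-butyrolactone.
   - *Fallback:* deliberately close the lactone with TsOH. Open it with NaI/TMSCl to the iodo acid, then esterify with TMSCHN2 to give 9, which replaces steps 5 and 6.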